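**Plan**

1. Retrosynthesis: the nine benzyl ethers and a C3 acetate come off last. The dihydropyran ring C of the flavan unit is then cut at C4–C4a and at C2–C3 in one stroke. This separates a mixed acetal (rings A and B already joined through O1–C2) from a flavonol carrying an (E)-2-acetoxyvinyl group at C5 of its benzo ring D.
2. Enabling feature: O1 is an aryl ether oxygen on ring A and its other substituent is the benzylic C2, so O1–C2 can be raised to an aryloxocarbenium ion. C4a=C8a–O1+=C2 is then a cationic 2-oxadiene, C4a is the only free ortho carbon of ring A (para to the C7 oxygen), and C3–C4 (oxygen on C3, aryl on C4) maps onto the enol ester of an arylacetaldehyde.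
3. Forward, flavonol half: rings D, F (pyranone) and E (catechol) from gallacetophenone and 3,4-bis(benzyloxy)benzaldehyde by Claisen–Schmidt/Algar–Flynn–Oyamada chemistry. Carbonyl-directed C5–H alkynylation, hydroboration and copper-mediated acetoxylation then install the E-enol acetate.
4. Forward, acetal half and end game: 2,3-bis(benzyloxy)phenol (ring A) is joined to the dimethyl acetal of the same aldehyde (ring B). Ring C is formed last by a catalytic asymmetric formal [4+2] annulation of oxa-Povarov type, followed by deacetylation and hydrogenolysis.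
5. Stereochemistry: the E geometry of the enol acetate and the endo mode give the 2,3-trans-3,4-trans ring. The absolute configuration (2R,3S,4R) comes from the chiral phosphoramide counteranion of the oxocarbenium ion.

Key step: step 11

Assumption: the sense of induction of the chiral acid cannot be derived with certainty from first principles; whichever catalyst antipode delivers the drawn enantiomer in a trial run is taken.

**Route**

Step 1
Reactants: 1 gallacetophenone [1-(2,3,4-trihydroxyphenyl)ethanone]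
Product: 2 1-[3,4-bis(benzyloxy)-2-hydroxyphenyl]ethanone
Conditions: BnBr (2.2 equiv), K2CO3, acetone, reflux
Reagents that add atoms: benzyl bromide, BrCc1ccccc1
Why: Williamson etherification in which the 2-hydroxyl, locked in a hydrogen bond to the acetyl carbonyl, is the least nucleophilic, so two equivalents of benzyl bromide should alkylate only the 3- and 4-hydroxyls.

Step 2
Reactants: 2 1-[3,4-bis(benzyloxy)-2-hydroxyphenyl]ethanone; 3 3,4-bis(benzyloxy)benzaldehyde
Product: 5 7,8-bis(benzyloxy)-2-[3,4-bis(benzyloxy)phenyl]-3-hydroxy-4H-chromen-4-one, via chalcone 4 (not isolated)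
Conditions: KOH (aq.), EtOH/THF, rt; then 30% H2O2, 0 °C → rt; acidic work-up
Reagents that add atoms: hydrogen peroxide, OO
Why: Claisen–Schmidt condensation should give the 2'-hydroxychalcone, and alkaline hydrogen peroxide then effects the Algar–Flynn–Oyamada oxidative cyclisation, which leads to the flavonol and not to an aurone because the chalcone has no 6'-substituent.

Step 3
Reactants: 5 7,8-bis(benzyloxy)-2-[3,4-bis(benzyloxy)phenyl]-3-hydroxy-4H-chromen-4-one
Product: 6 3,7,8-tris(benzyloxy)-2-[3,4-bis(benzyloxy)phenyl]-4H-chromen-4-one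
Conditions: BnBr, K2CO3, DMF, 60 °C
Reagents that add atoms: benzyl bromide, BrCc1ccccc1
Why: Williamson etherification of the acidic 3-hydroxyl, which also removes the chelating 3-hydroxy-4-keto site before the metal-catalysed step.

Step 4
Reactants: 6 3,7,8-tris(benzyloxy)-2-[3,4-bis(benzyloxy)phenyl]-4H-chromen-4-one
Product: 7 3,7,8-tris(benzyloxy)-2-[3,4-bis(benzyloxy)phenyl]-5-[(triisopropylsilyl)ethynyl]-4H-chromen-4-one
Conditions: TIPS-EBX (1.3 equiv), [RuCl2(p-cymene)]2 (5 mol %), AgSbF6 (20 mol %), 1,2-dichloroethane, 80 °C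
Reagents that add atoms: 1-[(triisopropylsilyl)ethynyl]-1,2-benziodoxol-3(1H)-one (TIPS-EBX), CC(C)[Si](C#CI1OC(=O)c2ccccc12)(C(C)C)C(C)C
Why: carbonyl-directed peri C–H alkynylation with an ethynylbenziodoxolone, in which the C4 ketone binds the cationic ruthenium and delivers it to C5–H through a five-membered metallacycle, a mode used for C5 functionalisation of chromones, flavones and 4-quinolones.

Step 5
Reactants: 7 3,7,8-tris(benzyloxy)-2-[3,4-bis(benzyloxy)phenyl]-5-[(triisopropylsilyl)ethynyl]-4H-chromen-4-one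
Product: 8 3,7,8-tris(benzyloxy)-2-[3,4-bis(benzyloxy)phenyl]-5-ethynyl-4H-chromen-4-one
Conditions: TBAF, wet THF, 0 °C
Reagents that add atoms: none
Why: fluoride-induced protodesilylation of the alkynylsilane, to which benzyl ethers and the flavone are inert.

Step 6
Reactants: 8 3,7,8-tris(benzyloxy)-2-[3,4-bis(benzyloxy)phenyl]-5-ethynyl-4H-chromen-4-one
Product: 10 potassium (E)-trifluoro{2-[3,7,8-tris(benzyloxy)-2-[3,4-bis(benzyloxy)phenyl]-4-oxo-4H-chromen-5-yl]vinyl}borate, via alkenyl pinacol boronate 9 (not isolated)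
Conditions: HBpin (1.5 equiv), Cp2Zr(H)Cl (10 mol %), Et3N (10 mol %), THF, 50 °C; then KHF2 (aq.), MeOH, rt
Reagents that add atoms: pinacolborane, B1OC(C)(C)C(C)(C)O1; potassium hydrogen difluoride, F.[F-].[K+]
Why: zirconocene-hydride-catalysed syn hydroboration of the terminal alkyne should place boron on the terminal carbon and fix the E geometry, and KHF2 converts the pinacol ester into the crystalline trifluoroborate.

Step 7
Reactants: 10 potassium (E)-trifluoro{2-[3,7,8-tris(benzyloxy)-2-[3,4-bis(benzyloxy)phenyl]-4-oxo-4H-chromen-5-yl]vinyl}borate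
Product: 11 (E)-2-[3,7,8-tris(benzyloxy)-2-[3,4-bis(benzyloxy)phenyl]-4-oxo-4H-chromen-5-yl]vinyl acetate
Conditions: AcOH (3 equiv), Cu(OAc)2 (10 mol %), DMAP (20 mol %), 4 Å molecular sieves, O2 (1 atm), CH2Cl2, rt
Reagents that add atoms: acetic acid, CC(=O)O
Why: Chan–Lam-type oxidative copper coupling of an alkenyltrifluoroborate with a carboxylic acid, which should form the C–O bond at the boron-bearing carbon with retention of the E geometry.

Step 8
Reactants: 12 2,3-bis(benzyloxy)benzaldehyde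
Product: 14 2,3-bis(benzyloxy)phenol, via aryl formate 13 (not isolated)
Conditions: mCPBA, CH2Cl2, rt; then K2CO3, MeOH, rt
Reagents that add atoms: 3-chloroperoxybenzoic acid (mCPBA), OOC(=O)c1cccc(Cl)c1
Why: Baeyer–Villiger (Dakin-type) oxidation in which the electron-rich aryl group migrates in preference to hydrogen, followed by methanolysis of the aryl formate.

Step 9
Reactants: 3 3,4-bis(benzyloxy)benzaldehyde
Product: 15 1,2-bis(benzyloxy)-4-(dimethoxymethyl)benzene
Conditions: HC(OMe)3, p-TsOH (cat.), MeOH, rt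
Reagents that add atoms: trimethyl orthoformate, COC(OC)OC
Why: acid-catalysed acetalisation driven to completion by the orthoformate as water scavenger.

Step 10
Reactants: 15 1,2-bis(benzyloxy)-4-(dimethoxymethyl)benzene; 14 2,3-bis(benzyloxy)phenol
Product: 17 1,2-bis(benzyloxy)-3-{[3,4-bis(benzyloxy)phenyl](methoxy)methoxy}benzene (racemic mixed aryl methyl acetal), via chloro ether 16 (not isolated)
Conditions: AcCl (1.05 equiv), CH2Cl2, 0 °C → rt; then 14, i-Pr2NEt, CH2Cl2, −20 °C → rt; chromatography on Et3N-deactivated silica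
Reagents that add atoms: none
Why: acetyl chloride should exchange one methoxy group for chloride through the stabilised oxocarbenium ion, and the phenol then displaces chloride at oxygen under amine base to give the mixed acetal, whose stereocentre is erased on ionisation in step 11.

Step 11
Reactants: 11 (E)-2-[3,7,8-tris(benzyloxy)-2-[3,4-bis(benzyloxy)phenyl]-4-oxo-4H-chromen-5-yl]vinyl acetate; 17 1,2-bis(benzyloxy)-3-{[3,4-bis(benzyloxy)phenyl](methoxy)methoxy}benzene (1.3 equiv)
Product: 20 (2R,3S,4R)-7,8-bis(benzyloxy)-2-[3,4-bis(benzyloxy)phenyl]-4-{3,7,8-tris(benzyloxy)-2-[3,4-bis(benzyloxy)phenyl]-4-oxo-4H-chromen-5-yl}chroman-3-yl acetate, via aryloxocarbenium ion 18 (not isolated), via benzylic cation 19 (not isolated)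
Conditions: enantiopure 3,3'-bis(2,4,6-triisopropylphenyl)-1,1'-binaphthyl-2,2'-diyl N-triflylphosphoramide (10 mol %) of the handedness that gives (2R,3S,4R)-20, 5 Å molecular sieves, CH2Cl2, −40 → −20 °C
Reagents that add atoms: none
Why: Proposed new method: the chiral acid ionises the methoxy group of 17 to the E-aryloxocarbenium ion 18 paired with the phosphoramide anion, the enol acetate attacks C2 of 18 through its oxygen-bearing carbon (the future C3) to give benzylic cation 19, and the only free ortho carbon of ring A (C4a, para to the C7 benzyloxy group) captures this cation and releases the proton that returns the catalyst. The closest known reaction types are the SnCl4-mediated oxa-Povarov annulation of aryl 2-oxadiene oxocarbenium ions with styrenes and the chiral phosphoric acid Povarov reaction of N-aryl imines with E-enecarbamates; new are the 2-acyloxystyrene partner and the control by a chiral counteranion. Ring C closes as a formal inverse-electron-demand [4+2] cycloaddition of C4a=C8a–O1+=C2 with C3=C4, the second bond forming by a 6-endo Friedel–Crafts attack through a chair-like array. C2 and C3 are set in the first bond formation, trans to each other because the E-oxocarbenium ion and the E-alkene combine with ring D endo, and in the absolute sense dictated by the face of 18 that the 2,4,6-triisopropylphenyl groups of the anion leave open. C4 follows from suprafacial addition across the E-alkene or, in the stepwise limit, from closure anti to the acetate that bridges the cation, which puts the flavonol equatorial and should give the all-trans (2R,3S,4R) ring. The step needs attack through the oxygen-bearing and not the aryl-bearing alkene carbon (the acetoxy group is a weak donor, while the benzylic cation is assisted by the para benzyloxy group of ring D, the peri C4 carbonyl and the acetate), closure on ring A and not on ring B (six- against five-membered ring) and loss of methanol and not of the phenol from 17 (both reversible, only 18 leads on, sieves bind methanol).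

Step 12
Reactants: 20 (2R,3S,4R)-7,8-bis(benzyloxy)-2-[3,4-bis(benzyloxy)phenyl]-4-{3,7,8-tris(benzyloxy)-2-[3,4-bis(benzyloxy)phenyl]-4-oxo-4H-chromen-5-yl}chroman-3-yl acetate
Product: 21 3,7,8-tris(benzyloxy)-2-[3,4-bis(benzyloxy)phenyl]-5-{(2R,3S,4R)-7,8-bis(benzyloxy)-2-[3,4-bis(benzyloxy)phenyl]-3-hydroxychroman-4-yl}-4H-chromen-4-one
Conditions: K2CO3, MeOH/THF (1:1), 0 °C → rt
Reagents that add atoms: none
Why: Zemplén-type methanolysis of the secondary acetate, which should touch no stereocentre because all phenols are still benzylated and no quinone methide can open ring C.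

Step 13
Reactants: 21 3,7,8-tris(benzyloxy)-2-[3,4-bis(benzyloxy)phenyl]-5-{(2R,3S,4R)-7,8-bis(benzyloxy)-2-[3,4-bis(benzyloxy)phenyl]-3-hydroxychroman-4-yl}-4H-chromen-4-one
Product: 22 2-(3,4-dihydroxyphenyl)-5-[(2R,3S,4R)-2-(3,4-dihydroxyphenyl)-3,7,8-trihydroxychroman-4-yl]-3,7,8-trihydroxy-4H-chromen-4-one (CNP0395591.2)
Conditions: H2 (1 atm), Pd(OH)2/C, THF/MeOH (1:1), rt; filtration and concentration under argon
Reagents that add atoms: none
Why: hydrogenolysis of the nine benzyl ethers over Pd(OH)2/C at one atmosphere and room temperature, conditions under which the flavonol double bond and the benzylic C2–O1 and C4–aryl bonds of ring C are expected to survive.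

**Compound list**

1 | gallacetophenone, 1-(2,3,4-trihydroxyphenyl)ethanone | CC(=O)c1ccc(O)c(O)c1O | starting material
2 | 1-[3,4-bis(benzyloxy)-2-hydroxyphenyl]ethanone | CC(=O)c1ccc(OCc2ccccc2)c(OCc2ccccc2)c1O | intermediate
3 | 3,4-bis(benzyloxy)benzaldehyde | O=Cc1ccc(OCc2ccccc2)c(OCc2ccccc2)c1 | starting material
4 | (E)-1-[3,4-bis(benzyloxy)-2-hydroxyphenyl]-3-[3,4-bis(benzyloxy)phenyl]prop-2-en-1-one (chalcone, not isolated) | O=C(/C=C/c1ccc(OCc2ccccc2)c(OCc2ccccc2)c1)c1ccc(OCc2ccccc2)c(OCc2ccccc2)c1O | intermediate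
5 | 7,8-bis(benzyloxy)-2-[3,4-bis(benzyloxy)phenyl]-3-hydroxy-4H-chromen-4-one | O=c1c(O)c(-c2ccc(OCc3ccccc3)c(OCc3ccccc3)c2)oc2c(OCc3ccccc3)c(OCc3ccccc3)ccc12 | intermediate
6 | 3,7,8-tris(benzyloxy)-2-[3,4-bis(benzyloxy)phenyl]-4H-chromen-4-one | O=c1c(OCc2ccccc2)c(-c2ccc(OCc3ccccc3)c(OCc3ccccc3)c2)oc2c(OCc3ccccc3)c(OCc3ccccc3)ccc12 | intermediate
7 | 3,7,8-tris(benzyloxy)-2-[3,4-bis(benzyloxy)phenyl]-5-[(triisopropylsilyl)ethynyl]-4H-chromen-4-one | O=c1c(OCc2ccccc2)c(-c2ccc(OCc3ccccc3)c(OCc3ccccc3)c2)oc2c(OCc3ccccc3)c(OCc3ccccc3)cc(C#C[Si](C(C)C)(C(C)C)C(C)C)c12 | intermediate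
8 | 3,7,8-tris(benzyloxy)-2-[3,4-bis(benzyloxy)phenyl]-5-ethynyl-4H-chromen-4-one | O=c1c(OCc2ccccc2)c(-c2ccc(OCc3ccccc3)c(OCc3ccccc3)c2)oc2c(OCc3ccccc3)c(OCc3ccccc3)cc(C#C)c12 | intermediate
9 | 3,7,8-tris(benzyloxy)-2-[3,4-bis(benzyloxy)phenyl]-5-[(E)-2-(4,4,5,5-tetramethyl-1,3,2-dioxaborolan-2-yl)vinyl]-4H-chromen-4-one (not isolated) | O=c1c(OCc2ccccc2)c(-c2ccc(OCc3ccccc3)c(OCc3ccccc3)c2)oc2c(OCc3ccccc3)c(OCc3ccccc3)cc(/C=C/B3OC(C)(C)C(C)(C)O3)c12 | intermediate
10 | potassium (E)-trifluoro{2-[3,7,8-tris(benzyloxy)-2-[3,4-bis(benzyloxy)phenyl]-4-oxo-4H-chromen-5-yl]vinyl}borate | O=c1c(OCc2ccccc2)c(-c2ccc(OCc3ccccc3)c(OCc3ccccc3)c2)oc2c(OCc3ccccc3)c(OCc3ccccc3)cc(/C=C/[B-](F)(F)F)c12.[K+] | intermediate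
11 | (E)-2-[3,7,8-tris(benzyloxy)-2-[3,4-bis(benzyloxy)phenyl]-4-oxo-4H-chromen-5-yl]vinyl acetate | O=c1c(OCc2ccccc2)c(-c2ccc(OCc3ccccc3)c(OCc3ccccc3)c2)oc2c(OCc3ccccc3)c(OCc3ccccc3)cc(/C=C/OC(C)=O)c12 | intermediate
12 | 2,3-bis(benzyloxy)benzaldehyde | O=Cc1cccc(OCc2ccccc2)c1OCc1ccccc1 | starting material
13 | 2,3-bis(benzyloxy)phenyl formate (not isolated) | O=COc1cccc(OCc2ccccc2)c1OCc1ccccc1 | intermediate
14 | 2,3-bis(benzyloxy)phenol | Oc1cccc(OCc2ccccc2)c1OCc1ccccc1 | intermediate
15 | 1,2-bis(benzyloxy)-4-(dimethoxymethyl)benzene | COC(OC)c1ccc(OCc2ccccc2)c(OCc2ccccc2)c1 | intermediate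
16 | 1,2-bis(benzyloxy)-4-[chloro(methoxy)methyl]benzene (not isolated) | COC(Cl)c1ccc(OCc2ccccc2)c(OCc2ccccc2)c1 | intermediate
17 | 1,2-bis(benzyloxy)-3-{[3,4-bis(benzyloxy)phenyl](methoxy)methoxy}benzene (racemic) | COC(Oc1cccc(OCc2ccccc2)c1OCc1ccccc1)c1ccc(OCc2ccccc2)c(OCc2ccccc2)c1 | intermediate
18 | (E)-[2,3-bis(benzyloxy)phenyl][3,4-bis(benzyloxy)benzylidene]oxonium ion, paired with the chiral phosphoramide anion (not isolated) | O(Cc1ccccc1)c1cccc(/[O+]=C/c2ccc(OCc3ccccc3)c(OCc3ccccc3)c2)c1OCc1ccccc1 | intermediate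
19 | (2R,3S)-configured C4 benzylic cation formed by addition of the oxygen-bearing alkene carbon of 11 to C2 of 18 (flavan numbering; not isolated) | O=c1c(OCc2ccccc2)c(-c2ccc(OCc3ccccc3)c(OCc3ccccc3)c2)oc2c(OCc3ccccc3)c(OCc3ccccc3)cc([CH+][C@H](OC(C)=O)[C@H](Oc3cccc(OCc4ccccc4)c3OCc3ccccc3)c3ccc(OCc4ccccc4)c(OCc4ccccc4)c3)c12 | intermediate
20 | (2R,3S,4R)-7,8-bis(benzyloxy)-2-[3,4-bis(benzyloxy)phenyl]-4-{3,7,8-tris(benzyloxy)-2-[3,4-bis(benzyloxy)phenyl]-4-oxo-4H-chromen-5-yl}chroman-3-yl acetate | O=c1c(OCc2ccccc2)c(-c2ccc(OCc3ccccc3)c(OCc3ccccc3)c2)oc2c(OCc3ccccc3)c(OCc3ccccc3)cc([C@@H]3c4ccc(OCc5ccccc5)c(OCc5ccccc5)c4O[C@H](c4ccc(OCc5ccccc5)c(OCc5ccccc5)c4)[C@H]3OC(C)=O)c12 | intermediate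
21 | 3,7,8-tris(benzyloxy)-2-[3,4-bis(benzyloxy)phenyl]-5-{(2R,3S,4R)-7,8-bis(benzyloxy)-2-[3,4-bis(benzyloxy)phenyl]-3-hydroxychroman-4-yl}-4H-chromen-4-one | O=c1c(OCc2ccccc2)c(-c2ccc(OCc3ccccc3)c(OCc3ccccc3)c2)oc2c(OCc3ccccc3)c(OCc3ccccc3)cc([C@@H]3c4ccc(OCc5ccccc5)c(OCc5ccccc5)c4O[C@H](c4ccc(OCc5ccccc5)c(OCc5ccccc5)c4)[C@H]3O)c12 | intermediate
22 | 2-(3,4-dihydroxyphenyl)-5-[(2R,3S,4R)-2-(3,4-dihydroxyphenyl)-3,7,8-trihydroxychroman-4-yl]-3,7,8-trihydroxy-4H-chromen-4-one | O=c1c(O)c(-c2ccc(O)c(O)c2)oc2c(O)c(O)cc([C@@H]3c4ccc(O)c(O)c4O[C@H](c4ccc(O)c(O)c4)[C@H]3O)c12 | target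

**Summary**

Total step count: 13. Longest linear sequence: 10 steps (steps 1–7, then 11–13); steps 8–10 form the convergent acetal branch.

Steps most likely to fail:

Step 11 (proposed new method). The chiral ion pair may discriminate the two faces of the oxocarbenium ion poorly, the enol acetate may react through its aryl-bearing carbon, or the acetal may decompose faster than the slow alkene addition takes place. The fallback uses known chemistry, sets out from 10 and comes back at 21. Compound 10 is coupled under the copper conditions of step 7 (CuBr, DMAP, 4 Å molecular sieves, O2) with (S)-2-methoxy-2-phenylacetic acid in place of acetic acid. This should give (E)-2-[3,7,8-tris(benzyloxy)-2-[3,4-bis(benzyloxy)phenyl]-4-oxo-4H-chromen-5-yl]vinyl (S)-2-methoxy-2-phenylacetate F1. F1 and 17 are annulated with stoichiometric SnCl4 in CH2Cl2 at −78 °C, the established achiral promoter for aryloxocarbenium/alkene annulations. The all-trans adduct is then expected as two diastereomers that differ in the sense of the three ring stereocentres. The wanted one, (2R,3S,4R)-7,8-bis(benzyloxy)-2-[3,4-bis(benzyloxy)phenyl]-4-{3,7,8-tris(benzyloxy)-2-[3,4-bis(benzyloxy)phenyl]-4-oxo-4H-chromen-5-yl}chroman-3-yl (S)-2-methoxy-2-phenylacetate F2, is separated by chromatography or crystallisation. Methanolysis (K2CO3, MeOH/THF) then gives 21. The absolute configuration in this variant comes from separation of covalent diastereomers instead of from the catalyst.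

Step 4. The ruthenium may be held in an unproductive chelate between the C4 carbonyl and the 3-benzyloxy oxygen, or C–H metalation next to the crowded ring may be too slow, so that the alkyne reagent is consumed by homocoupling. The fallback sets out from 6, comes back at 11 and bypasses steps 4–7. Carbonyl-directed oxidative C5 olefination of 6 with N-methoxy-N-methylacrylamide ([Cp*RhCl2]2, AgSbF6, Cu(OAc)2, 1,2-dichloroethane; the C5 alkenylation mode known for chromones and flavones) should give (E)-N-methoxy-N-methyl-3-[3,7,8-tris(benzyloxy)-2-[3,4-bis(benzyloxy)phenyl]-4-oxo-4H-chromen-5-yl]acrylamide F3. MeMgBr in THF at −78 °C converts it into (E)-4-[3,7,8-tris(benzyloxy)-2-[3,4-bis(benzyloxy)phenyl]-4-oxo-4H-chromen-5-yl]but-3-en-2-one F4. Baeyer–Villiger oxidation with migration of the alkenyl group (H2O2 with catalytic dibenzyl diselenide, or buffered mCPBA) then delivers the E-enol acetate 11.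

Step 7. Protodeboronation and partial loss of alkene geometry may compete with the copper-mediated C–O coupling. The fallback sets out from 10 and comes back at 11. Oxidation of the C–B bond (Oxone, acetone/H2O) gives 2-[3,7,8-tris(benzyloxy)-2-[3,4-bis(benzyloxy)phenyl]-4-oxo-4H-chromen-5-yl]acetaldehyde F5. O-Acetylation of its enolate (Ac2O, Et3N, DMAP) then gives the enol acetate as an E/Z mixture. The mixture is enriched in the E isomer by iodine-catalysed equilibration and 11 is separated by chromatography.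

Further compounds
F1 | step 11 | (E)-2-[3,7,8-tris(benzyloxy)-2-[3,4-bis(benzyloxy)phenyl]-4-oxo-4H-chromen-5-yl]vinyl (S)-2-methoxy-2-phenylacetate | O=c1c(OCc2ccccc2)c(-c2ccc(OCc3ccccc3)c(OCc3ccccc3)c2)oc2c(OCc3ccccc3)c(OCc3ccccc3)cc(/C=C/OC(=O)[C@@H](OC)c3ccccc3)c12
F2 | step 11 | (2R,3S,4R)-7,8-bis(benzyloxy)-2-[3,4-bis(benzyloxy)phenyl]-4-{3,7,8-tris(benzyloxy)-2-[3,4-bis(benzyloxy)phenyl]-4-oxo-4H-chromen-5-yl}chroman-3-yl (S)-2-methoxy-2-phenylacetate | O=c1c(OCc2ccccc2)c(-c2ccc(OCc3ccccc3)c(OCc3ccccc3)c2)oc2c(OCc3ccccc3)c(OCc3ccccc3)cc([C@@H]3c4ccc(OCc5ccccc5)c(OCc5ccccc5)c4O[C@H](c4ccc(OCc5ccccc5)c(OCc5ccccc5)c4)[C@H]3OC(=O)[C@@H](OC)c4ccccc4)c12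
F3 | step 4 | (E)-N-methoxy-N-methyl-3-[3,7,8-tris(benzyloxy)-2-[3,4-bis(benzyloxy)phenyl]-4-oxo-4H-chromen-5-yl]acrylamide | O=c1c(OCc2ccccc2)c(-c2ccc(OCc3ccccc3)c(OCc3ccccc3)c2)oc2c(OCc3ccccc3)c(OCc3ccccc3)cc(/C=C/C(=O)N(C)OC)c12
F4 | step 4 | (E)-4-[3,7,8-tris(benzyloxy)-2-[3,4-bis(benzyloxy)phenyl]-4-oxo-4H-chromen-5-yl]but-3-en-2-one | O=c1c(OCc2ccccc2)c(-c2ccc(OCc3ccccc3)c(OCc3ccccc3)c2)oc2c(OCc3ccccc3)c(OCc3ccccc3)cc(/C=C/C(C)=O)c12
F5 | step 7 | 2-[3,7,8-tris(benzyloxy)-2-[3,4-bis(benzyloxy)phenyl]-4-oxo-4H-chromen-5-yl]acetaldehyde | O=c1c(OCc2ccccc2)c(-c2ccc(OCc3ccccc3)c(OCc3ccccc3)c2)oc2c(OCc3ccccc3)c(OCc3ccccc3)cc(CC=O)c12
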